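**Plan**

1. Feature: C10 is a quaternary spiro carbon that carries C20H2–O and the chain C9–C8–C7(=O). This β-oxygenated quaternary centre is what a tertiary radical from a C10–C20 spiro epoxide leaves after adding to an acrylate, the C20 alkoxide then closing the δ-lactone on C7.
2. Retrosynthetic cuts, in order: C6–O silyl; C16–OH; C13–C16 (ring D); C8–C14 and C9–C11 (ring C, cycloaddition to a C8=C9 lactone); C8–C15; C2=C3 (loss of a C3 acetate); C9–C10 and O–C7 (key step); C10–C20 epoxide and C1–O; C4–C5 (ring A).
3. Forward: ring A by radical cyclisation of (R)-6,7-epoxygeranyl acetate → C1 oxygenation and spiro epoxide → spiro lactone → ring A enone → ring C by Diels–Alder reaction → ring D by 5-exo radical cyclisation → C16 hydroxylation → desilylation.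
4. Stereochemistry: the asymmetric epoxidation sets C3 (a relay centre, lost in step 13); C3 sets C5 in the cyclisation; C5 sets C10 in the key step; C10 steers the diene to one face of C8=C9 (C8 and C9, cis); the bridge fixes C13; exo attack on the ring D enolate sets C16.

Key step: step 11

Remark on numbering: atoms carry the numbers of the target (ring A: C1–C5, C10; C6 on C5; C20 on C10; lactone carbonyl C7; ring C: C8, C9, C11–C14; ring D: C15, C16; methyl C17). Geranyl C7, C6, C5, C4, C3, C2, C1 become C4, C3, C2, C1, C10, C5, C6, and the C3 methyl becomes C20.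

Assumption on the target: it is taken exactly as drawn, with C7 and C10 cis on ring C (lactone cis-fused to ring C), C11 on the same side of the lactone ring as C1, and the C16 hydroxyl exo (syn to C14).

Assumption on mixtures: 11 is drawn as the C10 epimer expected from peracid attack anti to the axial C4 methyl; its epimer would pass through the same C10 radical. Compounds 18, 24 and 25 are epimer mixtures at the centre named, and each such centre is erased or reset in the following step.

Step 1
Reactants: 1 geranyl acetate
Product: 2 (R)-6,7-epoxygeranyl acetate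
Conditions: D-fructose-derived ketone catalyst (1,2:4,5-di-O-isopropylidene-β-D-erythro-2,3-hexodiulo-2,6-pyranose, 0.3 equiv), KHSO5 (as 2KHSO5·KHSO4·K2SO4), K2CO3, Bu4NHSO4, MeCN/CH2(OMe)2/aq. Na2B4O7 buffer (pH 10.5), 0 °C
Reagents that add atoms: potassium peroxymonosulfate, [K+].[O-]S(=O)(=O)OO
Why: Shi asymmetric epoxidation (chiral dioxirane, spiro transition state) should attack only the electron-rich 6,7-alkene, the 2,3-alkene being deactivated by the allylic acetate, and the D-fructose-derived catalyst should give the (R)-epoxide, the centre from which all later ones are relayed.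

Step 2
Reactants: 2 (R)-6,7-epoxygeranyl acetate
Product: 3 [(1S,3R)-3-hydroxy-2,2-dimethyl-6-methylidenecyclohexyl]methyl acetate
Conditions: Cp2TiCl2 (2.2 equiv), Mn dust (8 equiv), THF, rt, slow addition of 2; 1 M HCl work-up
Reagents that add atoms: none
Why: Cp2TiCl (trivalent titanium) opens the epoxide homolytically to the tertiary C4 radical, which closes 6-endo-trig onto the trisubstituted alkene through a chair with the titanoxy and acetoxymethyl groups equatorial (C3 sets C5, cis), and the new tertiary C10 radical loses hydrogen to a second Cp2TiCl to give the exocyclic C10=C20 alkene, a radical epoxypolyene cyclisation known for epoxygeranyl esters.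

Step 3
Reactants: 3 hydroxy acetate
Product: 4 (1R,3S)-3-(hydroxymethyl)-2,2-dimethyl-4-methylidenecyclohexan-1-ol
Conditions: K2CO3 (0.2 equiv), MeOH, rt
Reagents that add atoms: none
Why: Base-catalysed transesterification removes the primary acetate, which would not survive the later lactone and ketone enolate steps.

Step 4
Reactants: 4 diol
Product: 5 C6 tert-butyldiphenylsilyl ether of 4
Conditions: tBuPh2SiCl (1.05 equiv), imidazole, CH2Cl2, 0 °C
Reagents that add atoms: tert-butyl(chloro)diphenylsilane, CC(C)(C)[Si](Cl)(c1ccccc1)c1ccccc1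
Why: Silylation with the bulky chlorosilane is selective for the primary alcohol over the neopentyl secondary one and installs a group meant to last until step 20.

Step 5
Reactants: 5 silyl ether alcohol
Product: 6 C3 acetate of 5
Conditions: Ac2O, DMAP (0.1 equiv), pyridine, rt
Reagents that add atoms: acetic anhydride, CC(=O)OC(C)=O
Why: DMAP-catalysed acylation caps the C3 hydroxyl as an acetate that later serves as the leaving group for the C2=C3 alkene.

Step 6
Reactants: 6 acetate
Product: 7 C1 allylic alcohol (hydroxyl axial, trans to the C5 arm)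
Conditions: SeO2 (0.5 equiv), tBuOOH (3 equiv), CH2Cl2, rt
Reagents that add atoms: selenium dioxide, O=[Se]=O (oxygen donor); tert-butyl hydroperoxide, CC(C)(C)OO (reoxidant that supplies the oxygen in turnover)
Why: SeO2 allylic oxidation (ene reaction, then 2,3-sigmatropic shift) hydroxylates the only allylic methylene, C1, without moving the exocyclic alkene; the axial alcohol anti to the C5 arm is expected by analogy with related 2-substituted methylenecyclohexanes, and any C1 epimer converges in step 7.

Step 7
Reactants: 7 allylic alcohol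
Product: 8 α-methylene ketone (C1=O, C10=C20)
Conditions: Dess–Martin periodinane (1.3 equiv), NaHCO3, CH2Cl2, 0 °C → rt
Reagents that add atoms: none
Why: Dess–Martin oxidation under buffered conditions should give the exocyclic enone without β-elimination of the C3 acetate.

Step 8
Reactants: 8 α-methylene ketone
Product: 9 C1 allylic alcohol (hydroxyl equatorial, cis to the C5 arm)
Conditions: NaBH4, CeCl3·7H2O, MeOH, −78 °C
Reagents that add atoms: none
Why: Luche 1,2-reduction delivers hydride axially to the C1 carbonyl, where only axial hydrogens at C3 and C5 are met, giving the equatorial alcohol cis to the equatorial C5 arm, the C1 configuration wanted for step 11.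

Step 9
Reactants: 9 allylic alcohol
Product: 10 C1 triethylsilyl ether
Conditions: Et3SiCl, imidazole, DMF, 0 °C → rt
Reagents that add atoms: chlorotriethylsilane, CC[Si](Cl)(CC)CC
Why: Silylation gives an ether that tolerates the radical step and can later be cleaved in the presence of the tert-butyldiphenylsilyl ether.

Step 10
Reactants: 10 silyl ether
Product: 11 ring A spiro epoxide (C10–C20 oxirane)
Conditions: mCPBA, NaHCO3, CH2Cl2, 0 °C
Reagents that add atoms: 3-chloroperbenzoic acid, OOC(=O)c1cccc(Cl)c1
Why: Prilezhaev epoxidation of the only alkene should occur mainly anti to the axial C4 methyl to give the drawn epoxide, and the configuration at C10 is of no consequence for step 11.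

Step 11
Reactants: 11 ring A spiro epoxide; 12 2,2,2-trifluoroethyl acrylate
Product: 14 spiro δ-lactone on ring A, via hydroxy ester 13 (not isolated)
Conditions: Cp2TiCl2 (1.5 equiv), Zn dust (3 equiv), 2,4,6-collidine·HCl (3 equiv), 12 (5 equiv), THF, rt
Reagents that add atoms: none
Why: Cp2TiCl (trivalent titanium, from Cp2TiCl2 and Zn) cleaves the C10–O bond of the spiro epoxide to a tertiary C10 radical with a titanium alkoxide on C20; the radical adds to the β-carbon of 12 (C9–C10 bond), a second Cp2TiCl reduces the α-ester radical to a titanium enolate, and collidinium chloride protonates it and returns Cp2TiCl2. The closest known reaction type is the Cp2TiCl-mediated reductive coupling of epoxides with acrylates followed by lactonisation, which is established for spiro epoxides of this 2,2-dimethyl-6-methylenecyclohexane class. The one ring formed, the δ-lactone, closes by 6-exo-trig acyl substitution of the C20 alkoxide on C7, made spontaneous by the trifluoroethoxide leaving group. The one new stereocentre, C10, is under substrate control: the planar radical is attacked anti to the C5 silyloxymethyl arm because the opposite face is closed by the axial C4 methyl (1,3-diaxial to the incoming acrylate), and the equatorial C1 silyl ether, cis to the arm, lies near the ring plane and leaves the reacting face free. The step needs homolysis towards the tertiary carbon and intermolecular addition faster than reduction of the radical to an alkyltitanium (which would lose the β-oxygen and return alkene 10); the higher substitution at C10, the slow reduction of a hindered tertiary radical and an excess of 12 should secure both. The epoxide configuration is erased at the radical, so either C10 epimer of 11 gives 14.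

Step 12
Reactants: 14 spiro δ-lactone
Product: 15 C1 alcohol
Conditions: PPTS (0.2 equiv), MeOH/CH2Cl2 (1:1), 0 °C → rt
Reagents that add atoms: none
Why: Mild acid-catalysed solvolysis cleaves the triethylsilyl ether while the primary tert-butyldiphenylsilyl ether, the acetate and the lactone remain, and the alcohol is oxidised at once so that acyl migration of the lactone to the C1 oxygen has no time to occur.

Step 13
Reactants: 15 C1 alcohol
Product: 17 ring A enone spiro lactone, via acetoxy ketone 16 (not isolated)
Conditions: Dess–Martin periodinane, NaHCO3, CH2Cl2, rt; then DBU (5 equiv), rt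
Reagents that add atoms: none
Why: Dess–Martin oxidation gives the C1 ketone, whose only α-hydrogens are on C2, so DBU effects E1cB loss of the C3 acetate to the C2=C3 enone, which has no enolisable hydrogen and removes the C1 substituent that would crowd the face of C9 on which C11 must later be attached.

Step 14
Reactants: 17 ring A enone spiro lactone
Product: 18 C8-propanoyl lactone (β-keto lactone)
Conditions: LiN(SiMe3)2 (2.2 equiv), THF, −78 °C; EtCOCl (1.1 equiv), −78 → −40 °C; aq. NH4Cl
Reagents that add atoms: propanoyl chloride, CCC(Cl)=O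
Why: Claisen-type C-acylation of the lactone lithium enolate, the only enolisable site, builds the C8–C15 bond, with the second equivalent of base taking up the acidic product; the C8 configuration is immaterial because C8 becomes trigonal in step 15.

Step 15
Reactants: 18 β-keto lactone
Product: 21 C8=C9 unsaturated 8-propanoyl lactone, via selenide 19 (not isolated), via selenoxide 20 (not isolated)
Conditions: PhSeCl, pyridine, CH2Cl2, 0 °C; then 30% H2O2, 0 °C → rt; product used directly
Reagents that add atoms: benzeneselenenyl chloride, Cl[Se]c1ccccc1 (PhSe of 19 and 20); hydrogen peroxide, OO (selenoxide oxygen of 20); none of these atoms remain in 21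
Why: Selenenylation of the β-dicarbonyl at C8, oxidation and selenoxide syn-elimination, for which only the C9 hydrogens are available, should give the doubly activated C8=C9 alkene.

Step 16
Reactants: 21 unsaturated 8-propanoyl lactone; 22 buta-1,3-diene
Product: 23 ring C cyclohexene adduct
Conditions: ZnCl2 (1.5 equiv), 22 (excess, condensed in), CH2Cl2, sealed tube, 0 °C → rt
Reagents that add atoms: none
Why: Lewis acid-catalysed Diels–Alder reaction of the chelated 2-acyl unsaturated lactone, a known dienophile class, builds ring C; suprafacial addition makes C7 and C10 cis on ring C as the target requires, and the diene should approach the face of C8=C9 flanked by the flat C1=O/C2=C3 unit, away from the C5 arm and the axial C4 methyl, which places C11 on the C1 side.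

Step 17
Reactants: 23 ring C cyclohexene adduct
Product: 24 C16 bromide
Conditions: LiN(SiMe3)2 (1.1 equiv), THF, −78 °C; then N-bromosuccinimide, −78 °C
Reagents that add atoms: N-bromosuccinimide, BrN1C(=O)CCC1=O
Why: Enolate bromination can occur only at C16, since C8 is quaternary and the ring A enone has no α- or γ-hydrogen, and the C16 configuration does not matter for the radical step.

Step 18
Reactants: 24 C16 bromide
Product: 25 bicyclo[3.2.1]octanone (ring D closed)
Conditions: Bu3SnH (1.2 equiv, slow addition), AIBN (0.1 equiv), PhH (0.01 M), 80 °C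
Reagents that add atoms: none
Why: Tin hydride radical cyclisation: bromine abstraction gives the C16 α-keto radical, which should add 5-exo-trig to C13 of the 1,2-disubstituted ring C alkene from the pseudoaxial acyl group, and the C12 radical takes hydrogen from Bu3SnH; the bridge can form on one face only so C13 follows from C8, and the C16 epimers converge in step 19.

Step 19
Reactants: 25 bicyclo[3.2.1]octanone
Product: 26 C16 exo-hydroxy ketone (C6 silyl ether of the target)
Conditions: KN(SiMe3)2 (1.3 equiv), THF, −78 °C; then 3-phenyl-2-(phenylsulfonyl)oxaziridine, −78 °C; aq. NH4Cl at −78 °C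
Reagents that add atoms: 3-phenyl-2-(phenylsulfonyl)oxaziridine, O=S(=O)(N1OC1c1ccccc1)c1ccccc1
Why: Enolate hydroxylation with an N-sulfonyloxaziridine: C16 is the only enolisable position, and the reagent should approach the enolate on the exo face (the side of the one-carbon bridge C14), away from the axial C11 hydrogen below the endo face, giving the tertiary alcohol exo and the methyl endo.

Step 20
Reactants: 26 C16 exo-hydroxy ketone
Product: 27 target CNP0530135.1
Conditions: HF·pyridine, pyridine, THF, 0 °C → rt
Reagents that add atoms: none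
Why: Fluoride cleavage of the silyl ether under buffered, non-basic conditions frees the C6 hydroxyl and avoids α-ketol rearrangement and lactone opening.

**Compound list**

1 | geranyl acetate, (2E)-3,7-dimethylocta-2,6-dien-1-yl acetate | CC(C)=CCC/C(C)=C/COC(C)=O | starting material
2 | (R)-6,7-epoxygeranyl acetate, (2E)-5-[(2R)-3,3-dimethyloxiran-2-yl]-3-methylpent-2-en-1-yl acetate | CC(=O)OC/C=C(C)/CC[C@H]1OC1(C)C | intermediate
3 | [(1S,3R)-3-hydroxy-2,2-dimethyl-6-methylidenecyclohexyl]methyl acetate (C3–OH cis to the C5 arm) | CC1(C)[C@H](O)CCC(=C)[C@@H]1COC(C)=O | intermediate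
4 | (1R,3S)-3-(hydroxymethyl)-2,2-dimethyl-4-methylidenecyclohexan-1-ol | CC1(C)[C@H](O)CCC(=C)[C@@H]1CO | intermediate
5 | (1R,3S)-3-[(tert-butyldiphenylsilyloxy)methyl]-2,2-dimethyl-4-methylidenecyclohexan-1-ol | CC1(C)[C@H](O)CCC(=C)[C@@H]1CO[Si](c5ccccc5)(c6ccccc6)C(C)(C)C | intermediate
6 | (1R,3S)-3-[(tert-butyldiphenylsilyloxy)methyl]-2,2-dimethyl-4-methylidenecyclohexyl acetate | CC1(C)[C@H](OC(C)=O)CCC(=C)[C@@H]1CO[Si](c5ccccc5)(c6ccccc6)C(C)(C)C | intermediate
7 | C1 allylic alcohol of 6, hydroxyl axial and trans to the C5 arm (C3–OAc, C6–OSitBuPh2, C10=C20) | CC1(C)[C@H](OC(C)=O)C[C@@H](O)C(=C)[C@@H]1CO[Si](c5ccccc5)(c6ccccc6)C(C)(C)C | intermediate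
8 | α-methylene ketone (C1=O, C10=C20, C3–OAc, C6–OSitBuPh2) | CC1(C)[C@H](OC(C)=O)CC(=O)C(=C)[C@@H]1CO[Si](c5ccccc5)(c6ccccc6)C(C)(C)C | intermediate
9 | C1 allylic alcohol epimeric with 7, hydroxyl equatorial and cis to the C5 arm | CC1(C)[C@H](OC(C)=O)C[C@H](O)C(=C)[C@@H]1CO[Si](c5ccccc5)(c6ccccc6)C(C)(C)C | intermediate
10 | C1 triethylsilyl ether of 9 | CC1(C)[C@H](OC(C)=O)C[C@H](O[Si](CC)(CC)CC)C(=C)[C@@H]1CO[Si](c5ccccc5)(c6ccccc6)C(C)(C)C | intermediate
11 | ring A spiro epoxide: C10–C20 oxirane with oxygen trans to the C5 arm, C1–OSiEt3 cis to the arm, C3–OAc, C6–OSitBuPh2 | CC1(C)[C@H](OC(C)=O)C[C@H](O[Si](CC)(CC)CC)[C@]2(CO2)[C@@H]1CO[Si](c5ccccc5)(c6ccccc6)C(C)(C)C | intermediate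
12 | 2,2,2-trifluoroethyl acrylate (2,2,2-trifluoroethyl prop-2-enoate) | C=CC(=O)OCC(F)(F)F | starting material
13 | δ-hydroxy ester: quaternary C10 bearing C20H2OH and CH2CH2CO2CH2CF3 (C9, C8, C7) | CC1(C)[C@H](OC(C)=O)C[C@H](O[Si](CC)(CC)CC)[C@](CCC(=O)OCC(F)(F)F)(CO)[C@@H]1CO[Si](c5ccccc5)(c6ccccc6)C(C)(C)C | intermediate
14 | spiro δ-lactone on ring A (C10–C20H2–O–C7(=O)–C8H2–C9H2; C20 cis and C9 trans to the C5 arm; C1–OSiEt3, C3–OAc, C6–OSitBuPh2) | CC1(C)[C@H](OC(C)=O)C[C@H](O[Si](CC)(CC)CC)[C@]2(COC(=O)CC2)[C@@H]1CO[Si](c5ccccc5)(c6ccccc6)C(C)(C)C | intermediate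
15 | C1 alcohol of 14 | CC1(C)[C@H](OC(C)=O)C[C@H](O)[C@]2(COC(=O)CC2)[C@@H]1CO[Si](c5ccccc5)(c6ccccc6)C(C)(C)C | intermediate
16 | C1 ketone with C3 acetate (spiro lactone) | CC1(C)[C@H](OC(C)=O)CC(=O)[C@]2(COC(=O)CC2)[C@@H]1CO[Si](c5ccccc5)(c6ccccc6)C(C)(C)C | intermediate
17 | ring A enone spiro lactone (C1=O, C2=C3, C6–OSitBuPh2) | CC1(C)C=CC(=O)[C@]2(COC(=O)CC2)[C@@H]1CO[Si](c5ccccc5)(c6ccccc6)C(C)(C)C | intermediate
18 | C8-propanoyl spiro lactone (β-keto lactone, C8 epimers) | CC1(C)C=CC(=O)[C@]2(COC(=O)C(C(=O)CC)C2)[C@@H]1CO[Si](c5ccccc5)(c6ccccc6)C(C)(C)C | intermediate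
19 | C8 phenylselanyl derivative of 18 | CC1(C)C=CC(=O)[C@]2(COC(=O)C([Se]c7ccccc7)(C(=O)CC)C2)[C@@H]1CO[Si](c5ccccc5)(c6ccccc6)C(C)(C)C | intermediate
20 | C8 selenoxide of 19 | CC1(C)C=CC(=O)[C@]2(COC(=O)C([Se](=O)c7ccccc7)(C(=O)CC)C2)[C@@H]1CO[Si](c5ccccc5)(c6ccccc6)C(C)(C)C | intermediate
21 | 8-propanoyl C8=C9 unsaturated spiro lactone | CC1(C)C=CC(=O)[C@]2(COC(=O)C(C(=O)CC)=C2)[C@@H]1CO[Si](c5ccccc5)(c6ccccc6)C(C)(C)C | intermediate
22 | buta-1,3-diene | C=CC=C | starting material
23 | Diels–Alder adduct: ring C cyclohexene (C12=C13), propanoyl on C8, lactone cis-fused to ring C, C11 on the C1 side | CC1(C)C=CC(=O)[C@]2(COC(=O)[C@@]3(C(=O)CC)CC=CC[C@H]32)[C@@H]1CO[Si](c5ccccc5)(c6ccccc6)C(C)(C)C | intermediate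
24 | C16 bromide of 23 (2-bromopropanoyl on C8, C16 epimers) | CC1(C)C=CC(=O)[C@]2(COC(=O)[C@@]3(C(=O)C(C)Br)CC=CC[C@H]32)[C@@H]1CO[Si](c5ccccc5)(c6ccccc6)C(C)(C)C | intermediate
25 | ring D closed: bicyclo[3.2.1]octanone with C15=O and C16–H/CH3 (C16 epimers), C6–OSitBuPh2 | CC1(C)C=CC(=O)[C@]2(COC(=O)[C@@]34C[C@@H](CC[C@H]32)C(C)C4=O)[C@@H]1CO[Si](c5ccccc5)(c6ccccc6)C(C)(C)C | intermediate
26 | C16 exo-hydroxy ketone, C6 tert-butyldiphenylsilyl ether of the target | CC1(C)C=CC(=O)[C@]2(COC(=O)[C@@]34C[C@@H](CC[C@H]32)[C@](C)(O)C4=O)[C@@H]1CO[Si](c5ccccc5)(c6ccccc6)C(C)(C)C | intermediate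
27 | target CNP0530135.1 | CC1(C)C=CC(=O)[C@]2(COC(=O)[C@@]34C[C@@H](CC[C@H]32)[C@](C)(O)C4=O)[C@@H]1CO | target

**Step count and risks**

Total steps: 20. Longest linear sequence: 20 steps (1 → 27); 12 and 22 are purchased.

Steps most likely to fail:

Step 18 (radical closure of ring D). The C16 radical may close onto C12 instead (6-endo, giving a bicyclo[2.2.2]octane), or take hydrogen from the stannane before it cyclises. Fallback: from 23, tBuMe2SiOTf and Et3N (CH2Cl2, 0 °C) give the C15 tert-butyldimethylsilyl enol ether F1. Pd(OAc)2 (divalent palladium, 1.1 equiv, MeCN, rt) then closes ring D by Saegusa-type oxidative cyclisation of the enol silane onto C12=C13. Carbopalladation occurs at C13, and β-hydride loss goes towards C11 because elimination towards the bridgehead C13 is not possible. This gives the C11=C12 unsaturated bicyclo[3.2.1]octenone F2. Hydrogenation with H2 over RhCl(PPh3)3, a catalyst expected to spare the hindered conjugated ring A alkene, should saturate C11=C12 and return to 25.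

Step 16 (Diels–Alder reaction). Cycloaddition at the neopentyl C9 terminus may be slow, leaving the sensitive dienophile time to polymerise or add water, and facial selectivity may erode if heating is needed. Fallback: from 21, the more electron-rich 2-(trimethylsilyloxy)buta-1,3-diene (PhMe, 60 °C, no Lewis acid) should give, with the same facial preference, the C12 trimethylsilyl enol ether cycloadduct F3. CsF and PhNTf2 (DME, rt) convert the enol silane regiospecifically into the C12 enol triflate F4. Reduction with Pd(OAc)2/PPh3, Bu3N and HCO2H (DMF, 60 °C; zerovalent palladium formed in the flask) replaces the triflate by hydrogen and returns to 23.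

Step 19 (C16 hydroxylation). Enolisation of the hindered bridged ketone may be incomplete, the enolate may add to the sulfonimine by-product, or the potassium alkoxide of the product may undergo α-ketol rearrangement. Fallback (Rubottom oxidation): from 25, Me3SiOTf and Et3N (CH2Cl2, 0 °C) give the C15 trimethylsilyl enol ether F5. mCPBA (NaHCO3, CH2Cl2, −20 °C) epoxidises it on the exo face, and silyl migration gives the C16 trimethylsilyloxy ketone F6. PPTS in MeOH removes the trimethylsilyl group and returns to 26.

**Further compounds**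

F1 | step 18 | C15 tert-butyldimethylsilyl enol ether of 23 | CC1(C)C=CC(=O)[C@]2(COC(=O)[C@@]3(C(O[Si](C)(C)C(C)(C)C)=CC)CC=CC[C@H]32)[C@@H]1CO[Si](c5ccccc5)(c6ccccc6)C(C)(C)C
F2 | step 18 | C11=C12 unsaturated bicyclo[3.2.1]octenone (ring D closed, C16 epimers) | CC1(C)C=CC(=O)[C@]2(COC(=O)[C@@]34C[C@@H](C=C[C@H]32)C(C)C4=O)[C@@H]1CO[Si](c5ccccc5)(c6ccccc6)C(C)(C)C
F3 | step 16 | C12 trimethylsilyl enol ether cycloadduct (C12=C13) | CC1(C)C=CC(=O)[C@]2(COC(=O)[C@@]3(C(=O)CC)CC=C(O[Si](C)(C)C)C[C@H]32)[C@@H]1CO[Si](c5ccccc5)(c6ccccc6)C(C)(C)C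
F4 | step 16 | C12 enol triflate (C12=C13) | CC1(C)C=CC(=O)[C@]2(COC(=O)[C@@]3(C(=O)CC)CC=C(OS(=O)(=O)C(F)(F)F)C[C@H]32)[C@@H]1CO[Si](c5ccccc5)(c6ccccc6)C(C)(C)C
F5 | step 19 | C15 trimethylsilyl enol ether of 25 (C15=C16) | CC1(C)C=CC(=O)[C@]2(COC(=O)[C@@]34C[C@@H](CC[C@H]32)C(C)=C4O[Si](C)(C)C)[C@@H]1CO[Si](c5ccccc5)(c6ccccc6)C(C)(C)C
F6 | step 19 | C16 exo-trimethylsilyloxy ketone | CC1(C)C=CC(=O)[C@]2(COC(=O)[C@@]34C[C@@H](CC[C@H]32)[C@](C)(O[Si](C)(C)C)C4=O)[C@@H]1CO[Si](c5ccccc5)(c6ccccc6)C(C)(C)C
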